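**Numbering used throughout:** 1 paeonol, 2 benzyl bromide, 3 O-benzylpaeonol, 4 arylglyoxal, 5 4-bromoresorcinol, 6 methanol, 7 α-hydroxy ketone (in flask), 8 α-methoxy ketone (in flask), 9 bromobenzofuran benzyl ether, 10 bromo bis-phenol, 11 prenylboronic acid pinacol ester, 12 target.

## Analysis of the target

The target is a 2-arylbenzofuran: a furan ring (O1, C2, C3, C3a, C7a) fused to benzo ring A (C4 to C7), with a separate benzene ring B on C2. Ring A carries a 3-methylbut-2-enyl (prenyl) group on C5 and a hydroxyl on C6, C3 carries a methoxy group, and ring B has a hydroxyl at C2' and a methoxy group at C4'. There is no stereocentre and no stereogenic double bond, so every problem is one of regiochemistry or chemoselectivity. The prenyl alkene next to the free C6 hydroxyl closes to a 2,2-dimethylchroman under Brønsted or Lewis acid and does not survive hydrogenation. The 3-methoxyfuran is an electron-rich enol ether that is open to oxidation and to hydrolysis in aqueous acid. The difficulty lies in telling four oxygen substituents apart (two methylated, two free), in placing an oxygen on C3, where ordinary substitution on a finished benzofuran does not put one, and in directing the prenyl group to C5 and not C7. The strategy rests on the oxidation pattern of C2–C3: C2 (bound to ring B and O1) is at the level of an aryl ketone carbon and C3 (bound to OMe and C3a) at that of an aldehyde carbon, which together make an arylglyoxal. C3a is para to the C6 oxygen and ortho to the oxygen on C7a, which makes it the most nucleophilic carbon of a resorcinol.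

## Retrosynthetic reasoning

**12 ⇒ 10 + 11.** The bond between C5 and the prenyl CH2 is cut first. The prenyl group is the one substituent that tolerates neither the acid of the ring-forming step nor a Lewis-acid deprotection, so it is attached last. A bromine on C5 of 10 marks the position. The forward reaction has to couple the aryl bromide with the allylboronate 11 at the unsubstituted allyl terminus, in the presence of two free phenols.

**10 ⇒ 9.** The O–benzyl bond on ring B is cut. The C2' oxygen needs a mask during ring formation, because a free phenol ortho to the dicarbonyl unit would close onto it and would also compete as a nucleophile. A benzyl ether is stable to protic acid. Its removal must spare two methyl ethers (one of them the C3 enol ether) and the C–Br bond, which rules out hydrogenolysis, and it must come before the prenyl group is present.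

**9 ⇒ 4 + 5 + 6.** Three bonds of the furan are cut together: C3–C3a, C3–OMe and O1–C2. Each lies next to an activating heteroatom, and the cut divides the molecule into a bought resorcinol 5 (ring A with O1, the C6 oxygen and the bromine), the arylglyoxal 4 (ring B with C2 and C3 at the right oxidation level) and methanol 6 (the C3 methoxy group). Nothing else gives this gain in one operation from such simple pieces. The forward reaction has to alkylate 5 at the carbon para to one hydroxyl and ortho to the other with the aldehyde carbon of 4 (giving 7), exchange the benzylic hydroxyl for methoxy (giving 8), and then close and dehydrate the furan.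

**4 ⇒ 3 ⇒ 1 + 2.** The aldehyde carbon of 4 is traced back to the acetyl methyl group of 3 by an α-oxidation, and the benzyl ether of 3 to paeonol 1 and benzyl bromide 2. Paeonol already holds the C2' oxygen and the C4' methoxy group of ring B in the right places, so ring B needs no construction.

## Alternatives that were turned down

**Alternative 1:** Ring A is built instead of bought. The C5–C6 bond is cut, which leads back to the fully substituted furan A2. Its two neighbouring side arms are a bis-silyl ketene acetal on the carbon next to oxygen and a (Z)-skipped dienyl chain on the next carbon, and they form a hexatriene with the furan C=C bond. On heating, the triene should close in a six-electron electrocyclisation, and loss of a silanol should aromatise ring A to the bis-silyl ether A1; fluoride would then free both phenols.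
- For it: the arms dictate where the prenyl group and the C6 oxygen sit. Ring A has no regiochemical question, no halogen is needed, the allyl coupling with its choice between the two allyl termini is avoided, and the final deprotection is harmless to the prenyl group and the enol ether. On all these points it is stronger than the chosen route.
- Against it: the difficulty moves into A2. This is a furan with four different substituents that already contains the 2-aryl-3-methoxy pattern, which is the real problem of the target, and it needs two further olefinations. The skipped diene can slip into conjugation, the ketene acetal is sensitive to moisture, and the ring closure must give up furan aromaticity while the inward substituent of the Z-alkene slows it.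
- Comparison: the sequence would run well beyond ten steps. The chosen route forms three furan bonds in one operation and needs five steps in all; it accepts one selectivity bet in exchange for that brevity.

**Alternative 2:** Ring B is taken apart at C1'–C2', C2'–C3' and C4'–C5', giving the benzofuranyl enone diazo ketone A4 and methoxyethyne A5. Irradiation should trigger a Wolff rearrangement to a vinylketene, which adds A5 in a [2+2] reaction. The cyclobutenone then opens, recloses in a six-electron process and tautomerises to A3, with the C2' hydroxyl free and the C4' methoxy group placed by the polarity of the alkyne. Acid removal of the methoxymethyl group would finish the synthesis.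
- For it: the C2' hydroxyl needs no protecting group and the substitution of ring B is fixed by mechanism. On this point the alternative is at least as strong as the chosen route.
- Against it: ring B has exactly the substitution of paeonol 1, so the key step is spent on the cheapest part of the molecule. A4 already contains the prenylated 3-methoxybenzofuran, whose construction remains unsolved. A carbene or ketene next to a prenyl alkene invites cyclopropanation and internal cycloaddition, A5 is volatile and unstable, and the final acidic deprotection beside a prenyl group risks chroman formation.
- Comparison: the chosen route takes ring B from 1 at the cost of one benzyl group and spends its one uncertain step on the furan, which is where the difficulty lies.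

**Alternative 3:** The C2=C3 bond is cut as an olefin. C2 becomes an ylide carbon bearing ring B and O1, and C3 the carbonyl carbon of a methyl ester, both held in the phosphonium salt A7. Base should form the ylide, which attacks the neighbouring ester carbonyl and expels a phosphine oxide, giving the bis-benzyl ether A6 with the C3 methoxy group taken from the ester. A6 differs from 9 only by a benzyl group on O6 and would be finished in the same way.
- For it: every furan atom is placed without an intermolecular regiochemical choice and without competition between nucleophiles, and the internal Wittig reaction of esters is established in benzofuran synthesis. The ring closure is therefore more predictable than the chosen key step, and on that point the alternative is stronger.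
- Against it: A7 is an α-aryloxybenzylphosphonium salt with an electron-rich aryl group. It has to be made from a ring B aldehyde derivative, is likely to ionise or hydrolyse, and its ylide can expel a phenoxide. The ester carbonyl is a poor acceptor flanked by two ortho substituents. The extra benzyl group, the ester, the salt formation and a stoichiometric phosphine oxide bring the route to about eight or nine steps.
- Comparison: the chosen route reaches the same kind of intermediate (9) in three steps from bought materials. It trades certainty for brevity, and keeps a stepwise fallback in reserve.

Key step: step 3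

Assumption: glyoxal 4 is drawn as the free 1,2-dicarbonyl compound; if it is handled as its hydrate, the hydrate is expected to enter step 3 in the same way, the extra water being taken up by the orthoformate.

## Route

Step 1
Reactants: 1 paeonol (2-hydroxy-4-methoxyacetophenone); 2 benzyl bromide
Product: 3 2-(benzyloxy)-4-methoxyacetophenone
Conditions: K2CO3, KI (cat.), DMF, 60 °C
Reagents that add atoms: none
Why: Williamson ether synthesis; the hydrogen-bonded ortho-hydroxy ketone needs carbonate in a dipolar solvent with gentle heating, and there is no other nucleophilic site.

Step 2
Reactants: 3 2-(benzyloxy)-4-methoxyacetophenone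
Product: 4 2-(benzyloxy)-4-methoxyphenylglyoxal
Conditions: SeO2, 1,4-dioxane/H2O (30:1), 100 °C; then toluene azeotrope
Reagents that add atoms: selenium dioxide, O=[Se]=O
Why: Riley oxidation of an aryl methyl ketone to the arylglyoxal through the enol and a selenium ester; the aryl methyl and benzyl ethers are not attacked under these conditions.

Step 3
Reactants: 4 2-(benzyloxy)-4-methoxyphenylglyoxal; 5 4-bromoresorcinol; 6 methanol
Product: 9 2-[2-(benzyloxy)-4-methoxyphenyl]-5-bromo-3-methoxybenzofuran-6-ol, via racemic alpha-hydroxy ketone 7 (not isolated), via racemic alpha-methoxy ketone 8 (not isolated)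
Conditions: p-TsOH·H2O (0.2 equiv), MeOH, 25 °C, 5 added slowly to 4 (1.2 equiv); then HC(OMe)3 (3 equiv), 60 °C
Reagents that add atoms: trimethyl orthoformate, COC(OC)OC (it releases methanol 6 when it takes up water, so its methoxy groups can also end up at C3)
Why: Proposed new method: the protonated aldehyde carbon of 4 should alkylate 5 in a Friedel–Crafts hydroxyalkylation (C3–C3a, giving 7), the benzylic hydroxyl of 7 should ionise to a cation with quinone methide character that the solvent 6 captures (C3–OMe, giving 8), and the ortho phenol should then add to the aryl ketone and the hemiketal lose water to give the aromatic furan (O1–C2); the closest known reaction type is the acid-catalysed three-component coupling of arylglyoxals, phenols and a nitrogen, sulfur or carbon nucleophile to 2-aryl-3-substituted benzofurans, in which an alcohol has not been shown as the third partner. The furan ring closes by a 5-exo-trig addition of the phenol oxygen to the carbonyl group, followed by elimination across C2–C3. No stereocentre remains, since the benzylic centre of 7 and 8 is racemic and becomes sp2. The orientation follows from the aldehyde carbon being the more electrophilic carbonyl carbon, so the arene ends up on C3 and the ketone carbon becomes C2. On 5 the step needs attack at C6 (resorcinol numbering), which is para to one hydroxyl and ortho to the other; the bromine occupies C4, C2 is crowded between two hydroxyls and C5 is meta to both. Capture by 6 and not by a second molecule of 5 is to be secured by using 6 as solvent, by adding 5 slowly to a small excess of 4, and by the aromatisation, which removes the ionisable centre. The orthoformate is held back until the C–C bond is made, so that the aldehyde is not masked beforehand, and it then takes up the water of condensation. The benzyl ether and the C–Br bond should not be touched by p-TsOH in methanol.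

Step 4
Reactants: 9 2-[2-(benzyloxy)-4-methoxyphenyl]-5-bromo-3-methoxybenzofuran-6-ol
Product: 10 5-bromo-2-(2-hydroxy-4-methoxyphenyl)-3-methoxybenzofuran-6-ol
Conditions: BCl3 (3 equiv), C6HMe5 (4 equiv), CH2Cl2, −78 °C; then MeOH/H2O
Reagents that add atoms: none
Why: Lewis-acid cleavage of an aryl benzyl ether with pentamethylbenzene as a non-basic trap for the benzyl cation; at −78 °C aryl methyl ethers and the C–Br bond should remain, and the trap keeps the cation off the electron-rich rings. It is done before the prenyl group is present, because that group would not tolerate BCl3.

Step 5
Reactants: 10 5-bromo-2-(2-hydroxy-4-methoxyphenyl)-3-methoxybenzofuran-6-ol; 11 prenylboronic acid pinacol ester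
Product: 12 2-(2-hydroxy-4-methoxyphenyl)-3-methoxy-5-(3-methylbut-2-enyl)benzofuran-6-ol
Conditions: PdCl2(IPent)(3-chloropyridine) (3 mol %; IPent = 1,3-bis[2,6-di(pentan-3-yl)phenyl]imidazol-2-ylidene), KOH (5 M aq, 5 equiv), THF, 70 °C, degassed
Reagents that add atoms: none
Why: Suzuki–Miyaura allyl–aryl coupling; with a very bulky carbene ligand on palladium the allyl group should be bound through its unsubstituted terminus at reductive elimination, which gives the linear prenyl arene and not the 1,1-dimethylallyl isomer. The excess hydroxide covers both phenols, which react as phenoxides.

## Compound list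

1 | paeonol (2-hydroxy-4-methoxyacetophenone) | COc1ccc(C(C)=O)c(O)c1 | starting material
2 | benzyl bromide | BrCc1ccccc1 | starting material
3 | 2-(benzyloxy)-4-methoxyacetophenone | COc1ccc(C(C)=O)c(OCc2ccccc2)c1 | intermediate
4 | 2-(benzyloxy)-4-methoxyphenylglyoxal | COc1ccc(C(=O)C=O)c(OCc2ccccc2)c1 | intermediate
5 | 4-bromoresorcinol | Oc1ccc(Br)c(O)c1 | starting material
6 | methanol | CO | starting material
7 | 1-[2-(benzyloxy)-4-methoxyphenyl]-2-(5-bromo-2,4-dihydroxyphenyl)-2-hydroxyethanone (racemic) | COc1ccc(C(=O)C(O)c2cc(Br)c(O)cc2O)c(OCc2ccccc2)c1 | intermediate (not isolated)
8 | 1-[2-(benzyloxy)-4-methoxyphenyl]-2-(5-bromo-2,4-dihydroxyphenyl)-2-methoxyethanone (racemic) | COc1ccc(C(=O)C(OC)c2cc(Br)c(O)cc2O)c(OCc2ccccc2)c1 | intermediate (not isolated)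
9 | 2-[2-(benzyloxy)-4-methoxyphenyl]-5-bromo-3-methoxybenzofuran-6-ol | COc1ccc(-c2oc3cc(O)c(Br)cc3c2OC)c(OCc2ccccc2)c1 | intermediate
10 | 5-bromo-2-(2-hydroxy-4-methoxyphenyl)-3-methoxybenzofuran-6-ol | COc1ccc(-c2oc3cc(O)c(Br)cc3c2OC)c(O)c1 | intermediate
11 | prenylboronic acid pinacol ester | CC(C)=CCB1OC(C)(C)C(C)(C)O1 | starting material
12 | 2-(2-hydroxy-4-methoxyphenyl)-3-methoxy-5-(3-methylbut-2-enyl)benzofuran-6-ol | COc1ccc(-c2oc3cc(O)c(CC=C(C)C)cc3c2OC)c(O)c1 | target

## Step count and risks

Total step count: 5. Longest linear sequence: 5 steps (1 → 3 → 4 → 9 → 10 → 12); 5, 6 and 11 enter as bought.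

**Step 3 (key step, proposed new method).** The most likely failure is capture of the benzylic cation by a second molecule of the resorcinol instead of methanol. That C–C bond formation is irreversible, whereas the C–O bond to methanol is reversible until the furan has aromatised. Attack at the crowded carbon between the two hydroxyls, or stalling before dehydration, are lesser risks.

The fallback uses known chemistry only, sets out from 5 and 2, and returns to the route at 8 and hence 9:
- 5 would be formylated under Vilsmeier–Haack conditions (POCl3, DMF) at the same carbon that the key step uses, giving 5-bromo-2,4-dihydroxybenzaldehyde F1.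
- Both phenols would be masked (chloromethyl methyl ether, i-Pr2NEt) to give 5-bromo-2,4-bis(methoxymethoxy)benzaldehyde F2.
- Separately, commercial 2-hydroxy-4-methoxybenzaldehyde would be benzylated with 2 (K2CO3, DMF) to 2-(benzyloxy)-4-methoxybenzaldehyde F3, and this converted with propane-1,3-dithiol and BF3·OEt2 into 2-[2-(benzyloxy)-4-methoxyphenyl]-1,3-dithiane F4.
- In a Corey–Seebach reaction, F4 would be deprotonated (n-BuLi, THF, −78 °C) and added to F2, and the lithium alkoxide methylated in the same flask (MeI, DMPU), giving the dithiane methyl ether 2-[2-(benzyloxy)-4-methoxyphenyl]-2-{[5-bromo-2,4-bis(methoxymethoxy)phenyl](methoxy)methyl}-1,3-dithiane F5.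
- Unmasking with MeI and CaCO3 in aqueous MeCN would give the protected α-methoxy ketone 1-[2-(benzyloxy)-4-methoxyphenyl]-2-[5-bromo-2,4-bis(methoxymethoxy)phenyl]-2-methoxyethanone F6.
- HCl in methanol would remove both methoxymethyl groups to give 8, which cyclodehydrates to 9 under the same conditions. No free resorcinol is present here to compete, and exchange of the benzylic methoxy group with the solvent is degenerate.

**Step 5.** Oxidative addition of zerovalent palladium into a C–Br bond ortho to a phenoxide may be slow. Reductive elimination through the substituted allyl terminus would give the reverse-prenyl isomer, and protodeboronation of 11 can use up the reagent.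

The fallback sets out from 10 and returns at 12:
- Both phenols would be silylated (triisopropylsilyl triflate, 2,6-lutidine) to the 10 bis(triisopropylsilyl) ether F7.
- Bromine–lithium exchange (t-BuLi, THF, −78 °C), transmetalation with CuBr·SMe2 and alkylation of the arylcopper with prenyl bromide at the primary carbon should give the bis(triisopropylsilyl) ether F8 of the target.
- Tetrabutylammonium fluoride in THF would then free 12.
- The bulky silyl groups are chosen so that the ortho-lithiated silyl ether does not undergo oxygen-to-carbon silyl migration.

**Step 4.** Boron bound to the freed C2' oxygen sits close to the C3 methoxy group, so a methyl ether could be lost together with the benzyl group. C-benzylation of the electron-rich rings is possible if the cation trap is outcompeted.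

The fallback changes the protecting group from the start. It sets out from 1 and returns at 10, and it assumes that the ring-forming method of step 3 has already been shown to work:
- 1 would be converted with p-toluenesulfonyl chloride, Et3N and 4-(dimethylamino)pyridine into 2-acetyl-5-methoxyphenyl 4-methylbenzenesulfonate F9.
- Oxidation with SeO2 as in step 2 would give 5-methoxy-2-(oxoacetyl)phenyl 4-methylbenzenesulfonate F10.
- Condensation with 5 and 6 as in step 3 would give 2-(5-bromo-6-hydroxy-3-methoxybenzofuran-2-yl)-5-methoxyphenyl 4-methylbenzenesulfonate F11. The sulfonate is inert to acid and makes the ketone more electrophilic.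
- Hydrolysis with KOH in MeOH/H2O at 65 °C would give 10 without any Lewis acid.

## Further compounds

F1 | step 3 | 5-bromo-2,4-dihydroxybenzaldehyde | O=Cc1cc(Br)c(O)cc1O
F2 | step 3 | 5-bromo-2,4-bis(methoxymethoxy)benzaldehyde | O=Cc1cc(Br)c(OCOC)cc1OCOC
F3 | step 3 | 2-(benzyloxy)-4-methoxybenzaldehyde | COc1ccc(C=O)c(OCc2ccccc2)c1
F4 | step 3 | 2-[2-(benzyloxy)-4-methoxyphenyl]-1,3-dithiane | COc1ccc(C2SCCCS2)c(OCc2ccccc2)c1
F5 | step 3 | 2-[2-(benzyloxy)-4-methoxyphenyl]-2-{[5-bromo-2,4-bis(methoxymethoxy)phenyl](methoxy)methyl}-1,3-dithiane (racemic) | COc1ccc(C2(C(OC)c3cc(Br)c(OCOC)cc3OCOC)SCCCS2)c(OCc2ccccc2)c1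
F6 | step 3 | 1-[2-(benzyloxy)-4-methoxyphenyl]-2-[5-bromo-2,4-bis(methoxymethoxy)phenyl]-2-methoxyethanone (racemic) | COc1ccc(C(=O)C(OC)c2cc(Br)c(OCOC)cc2OCOC)c(OCc2ccccc2)c1
F7 | step 5 | 10 bis(triisopropylsilyl) ether | COc1ccc(-c2oc3cc(O[Si](C(C)C)(C(C)C)C(C)C)c(Br)cc3c2OC)c(O[Si](C(C)C)(C(C)C)C(C)C)c1
F8 | step 5 | bis(triisopropylsilyl) ether of the target | COc1ccc(-c2oc3cc(O[Si](C(C)C)(C(C)C)C(C)C)c(CC=C(C)C)cc3c2OC)c(O[Si](C(C)C)(C(C)C)C(C)C)c1
F9 | step 4 | 2-acetyl-5-methoxyphenyl 4-methylbenzenesulfonate | COc1ccc(C(C)=O)c(OS(=O)(=O)c2ccc(C)cc2)c1
F10 | step 4 | 5-methoxy-2-(oxoacetyl)phenyl 4-methylbenzenesulfonate | COc1ccc(C(=O)C=O)c(OS(=O)(=O)c2ccc(C)cc2)c1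
F11 | step 4 | 2-(5-bromo-6-hydroxy-3-methoxybenzofuran-2-yl)-5-methoxyphenyl 4-methylbenzenesulfonate | COc1ccc(-c2oc3cc(O)c(Br)cc3c2OC)c(OS(=O)(=O)c2ccc(C)cc2)c1
A1 | alternative 1 | 6-O-tert-butyldimethylsilyl 2'-O-triisopropylsilyl bis-ether of the target | COc1ccc(-c2oc3cc(O[Si](C)(C)C(C)(C)C)c(CC=C(C)C)cc3c2OC)c(O[Si](C(C)C)(C(C)C)C(C)C)c1
A2 | alternative 1 | 5-[2,2-bis(tert-butyldimethylsilyloxy)vinyl]-3-methoxy-4-[(Z)-5-methylhexa-1,4-dienyl]-2-[4-methoxy-2-(triisopropylsilyloxy)phenyl]furan | COc1ccc(-c2oc(C=C(O[Si](C)(C)C(C)(C)C)O[Si](C)(C)C(C)(C)C)c(/C=C\CC=C(C)C)c2OC)c(O[Si](C(C)C)(C(C)C)C(C)C)c1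
A3 | alternative 2 | 6-O-methoxymethyl ether of the target | COc1ccc(-c2oc3cc(OCOC)c(CC=C(C)C)cc3c2OC)c(O)c1
A4 | alternative 2 | (E)-1-diazo-4-[3-methoxy-6-(methoxymethoxy)-5-(3-methylbut-2-enyl)benzofuran-2-yl]but-3-en-2-one | COc1c(/C=C/C(=O)C=[N+]=[N-])oc2cc(OCOC)c(CC=C(C)C)cc12
A5 | alternative 2 | methoxyethyne | C#COC
A6 | alternative 3 | 6-(benzyloxy)-2-[2-(benzyloxy)-4-methoxyphenyl]-5-bromo-3-methoxybenzofuran | COc1ccc(-c2oc3cc(OCc4ccccc4)c(Br)cc3c2OC)c(OCc2ccccc2)c1
A7 | alternative 3 | {[2-(benzyloxy)-4-methoxyphenyl][5-(benzyloxy)-4-bromo-2-(methoxycarbonyl)phenoxy]methyl}triphenylphosphonium bromide | COC(=O)c1cc(Br)c(OCc2ccccc2)cc1OC(c1ccc(OC)cc1OCc1ccccc1)[P+](c1ccccc1)(c1ccccc1)c1ccccc1.[Br-]
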